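## Retrosynthetic overview

1. Target ⇒ ring B bromohydrin formation (NBS/H2O) on a 10-bromo-α-chamigrene-type diene; this sets C2 and C3 last.
2. Diene ⇒ symmetric spiro 3,7-diketone: both ketones become methyl-bearing alkenes via enol triflates, and a chiral lithium amide chooses C2 over C4, which makes the spiro carbon C6 stereogenic.
3. Diketone ⇒ spiro cyclohexadienone ⇒ 4-(1-hydroxycyclopentyl)phenol: oxidative dearomatization with semipinacol ring expansion (cyclopentanol → cyclohexanone) forms ring A and the spiro carbon.
4. Aryl cyclopentanol ⇒ 4-bromophenol + (S)-3-bromo-2,2-dimethylcyclopentanone.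
5. Bromoketone ⇒ (R)-1,2-dimethylcyclopent-2-en-1-ol by a bromonium-triggered semipinacol 1,2-methyl shift ⇒ 2-methylcyclopent-2-enone. Ring order: cyclopentane (bought) → ring A by ring expansion onto the arene → ring B by saturation of the dienone.

Convention: spiro compounds are numbered as in the target name (ring B = C1–C5, spiro carbon = C6, ring A = C7–C11). The target SMILES corresponds to (2R,3R,6R,10S).

## Route

Step 1
Reactants: 1 2-methylcyclopent-2-en-1-one
Product: 2 (R)-1,2-dimethylcyclopent-2-en-1-ol
Conditions: Me2Zn (2.0 equiv), Ti(OiPr)4 (1.2 equiv), trans-cyclohexane-1,2-diamine bis(camphorsulfonamide) diol ligand (10 mol%, the enantiomer that gives the R alcohol), toluene/hexane, rt, 36 h; then H2O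
Reagents that add atoms: dimethylzinc C[Zn]C
Why: Catalytic asymmetric 1,2-addition of a dialkylzinc to a ketone under a chiral titanium bis(sulfonamide) complex, a reaction that works well for 2-substituted cyclic enones; the ligand enantiomer fixes the carbonyl face attacked and so sets the R carbinol.

Step 2
Reactants: 2 (R)-1,2-dimethylcyclopent-2-en-1-ol
Product: 3 (S)-3-bromo-2,2-dimethylcyclopentan-1-one
Conditions: NBS (1.05 equiv), CH2Cl2/(CF3)2CHOH 4:1, −40 °C, dark, 1 h
Reagents that add atoms: N-bromosuccinimide O=C1CCC(=O)N1Br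
Why: Proposed new method: a bromonium-triggered semipinacol rearrangement with 1,2-methyl shift, in which Br+ (NBS activated by hydrogen bonding to the fluoro alcohol) adds to the alkene face syn to the hydroxyl (smaller than the C1 methyl and hydrogen-bond directing), so that in the bromiranium-like transition state only the C1 methyl is anti-periplanar to the breaking tertiary C–Br bond and migrates while the hydroxyl becomes the ketone, which relays the carbinol configuration to C3 (bromine on the former hydroxyl face, S) and creates the gem-dimethyl quaternary carbon; the ring C–C bond lies in the alkene plane and cannot migrate, and the closest known reactions are halonium-induced semipinacol rearrangements of allylic alcohols with aryl shift or strained-ring expansion and the Lewis-acid semipinacol of 2,3-epoxy alcohols with alkyl shift.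

Step 3
Reactants: 3 (S)-3-bromo-2,2-dimethylcyclopentan-1-one, 4 4-bromophenol
Product: 6 4-[(1S,3S)-3-bromo-1-hydroxy-2,2-dimethylcyclopentyl]phenol, via lithium 4-lithiophenolate 5 (not isolated)
Conditions: 4 (1.2 equiv), n-BuLi (1.2 equiv), THF, −78 °C; t-BuLi (2.4 equiv), −78 → −40 °C; then 3, −78 °C, 1 h; then H2O
Reagents that add atoms: none
Why: Bromine–lithium exchange on the lithium phenolate and 1,2-addition of the aryllithium to the ketone; the neopentyl secondary bromide does not exchange with an aryllithium at −78 °C, attack is mainly anti to the C3 bromine (1S), and the minor C1 epimer converges in step 4 because C1 becomes a carbonyl carbon.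

Step 4
Reactants: 6 4-[(1S,3S)-3-bromo-1-hydroxy-2,2-dimethylcyclopentyl]phenol
Product: 7 (10S)-10-bromo-11,11-dimethylspiro[5.5]undeca-1,4-diene-3,7-dione
Conditions: PhI(OAc)2 (1.1 equiv), (CF3)2CHOH, 0 °C, 5 min
Reagents that add atoms: none
Why: Oxidative dearomatization of a para-substituted phenol by a trivalent iodine reagent with semipinacol ring expansion, in which two-electron oxidation makes the para carbon electrophilic and the more substituted C1–C2 bond of the cyclopentanol (the quaternary carbon) shifts to it as the carbinol becomes the ketone, giving the cyclohexanone ring A and the spiro quaternary carbon; no stereocenter is formed because ring B is still symmetric.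

Step 5
Reactants: 7 (10S)-10-bromo-11,11-dimethylspiro[5.5]undeca-1,4-diene-3,7-dione
Product: 8 (10S)-10-bromo-11,11-dimethylspiro[5.5]undecane-3,7-dione
Conditions: H2 (1 atm), 5% Pd/C, EtOAc, rt, stopped after 2 equiv H2
Reagents that add atoms: none
Why: Heterogeneous catalytic hydrogenation of the two disubstituted enone C=C bonds of a cross-conjugated dienone that cannot aromatize; the unactivated alkyl bromide and both ketones survive neutral conditions, and the acid- and nucleophile-sensitive 4-acyl dienone is removed.

Step 6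
Reactants: 8 (10S)-10-bromo-11,11-dimethylspiro[5.5]undecane-3,7-dione
Product: 10 (6S,10S)-10-bromo-11,11-dimethylspiro[5.5]undeca-2,7-diene-3,7-diyl bis(trifluoromethanesulfonate), via dilithium bis-enolate 9 (not isolated)
Conditions: (S,S)-bis(1-phenylethyl)amine (2.5 equiv), n-BuLi (2.4 equiv), LiCl (2.5 equiv), THF, −78 °C; add 8, 1 h; PhNTf2 (2.6 equiv), −78 → 0 °C; then H2O
Reagents that add atoms: N-phenylbis(trifluoromethanesulfonimide) O=S(=O)(N(c1ccccc1)S(=O)(=O)C(F)(F)F)C(F)(F)F
Why: Group-selective deprotonation of a 4,4-disubstituted cyclohexanone by a chiral lithium amide followed by O-triflation of the enolates; ring B is held with the CMe2 carbon equatorial, the base removes the axial C2–H in preference to the C4–H and thereby makes C6 a stereocenter (S in the triflate), while the C7 ketone can only enolize toward C8.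

Step 7
Reactants: 10 (6S,10S)-10-bromo-11,11-dimethylspiro[5.5]undeca-2,7-diene-3,7-diyl bis(trifluoromethanesulfonate)
Product: 11 (6R,10S)-10-bromo-3,7,11,11-tetramethylspiro[5.5]undeca-2,7-diene
Conditions: MeZnCl (4 equiv), Pd(PPh3)4 (5 mol%), THF, 60 °C
Reagents that add atoms: methylzinc chloride C[Zn]Cl
Why: Double Negishi cross-coupling of alkenyl triflates, in which zerovalent palladium inserts into the two C–OTf bonds but not into the unactivated neopentyl C–Br bond; no stereocenter is touched (the descriptor at C6 changes only through priorities).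

Step 8
Reactants: 11 (6R,10S)-10-bromo-3,7,11,11-tetramethylspiro[5.5]undeca-2,7-diene
Product: 12 (2R,3R,6R,10S)-2,10-dibromo-3,7,11,11-tetramethylspiro[5.5]undec-7-en-3-ol
Conditions: NBS (1.05 equiv), THF/H2O 4:1, 0 °C, dark
Reagents that add atoms: N-bromosuccinimide O=C1CCC(=O)N1Br; water O
Why: Bromohydrin formation, in which the ring B alkene reacts in preference to the C7=C8 alkene flanked by two quaternary carbons, Br+ adds to the face anti to the axial C7 carbon and water opens at the tertiary C3 (Markovnikov) anti to bromine, giving the 2R,3R trans bromohydrin with bromine and hydroxyl both equatorial.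

## Compound list

1 | 2-methylcyclopent-2-en-1-one | CC1=CCCC1=O | starting material
2 | (R)-1,2-dimethylcyclopent-2-en-1-ol | C[C@@]1(O)CCC=C1C | intermediate
3 | (S)-3-bromo-2,2-dimethylcyclopentan-1-one | O=C1CC[C@H](Br)C1(C)C | intermediate
4 | 4-bromophenol | Oc1ccc(Br)cc1 | starting material
5 | lithium 4-lithiophenolate | [Li]Oc1ccc([Li])cc1 | intermediate (not isolated)
6 | 4-[(1S,3S)-3-bromo-1-hydroxy-2,2-dimethylcyclopentyl]phenol | Oc1ccc(cc1)[C@@]2(O)CC[C@H](Br)C2(C)C | intermediate
7 | (10S)-10-bromo-11,11-dimethylspiro[5.5]undeca-1,4-diene-3,7-dione | O=C1C=CC2(C=C1)C(=O)CC[C@H](Br)C2(C)C | intermediate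
8 | (10S)-10-bromo-11,11-dimethylspiro[5.5]undecane-3,7-dione | O=C1CCC2(CC1)C(=O)CC[C@H](Br)C2(C)C | intermediate
9 | dilithium (6S,10S)-10-bromo-11,11-dimethylspiro[5.5]undeca-2,7-diene-3,7-bis(olate) | [Li]OC1=CC[C@H](Br)C(C)(C)[C@@]12CCC(O[Li])=CC2 | intermediate (not isolated)
10 | (6S,10S)-10-bromo-11,11-dimethylspiro[5.5]undeca-2,7-diene-3,7-diyl bis(trifluoromethanesulfonate) | FC(F)(F)S(=O)(=O)OC1=CC[C@H](Br)C(C)(C)[C@@]12CCC(OS(=O)(=O)C(F)(F)F)=CC2 | intermediate
11 | (6R,10S)-10-bromo-3,7,11,11-tetramethylspiro[5.5]undeca-2,7-diene | CC1=CC[C@H](Br)C(C)(C)[C@@]12CCC(C)=CC2 | intermediate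
12 | (2R,3R,6R,10S)-2,10-dibromo-3,7,11,11-tetramethylspiro[5.5]undec-7-en-3-ol | CC1=CC[C@H](Br)C(C)(C)[C@@]12CC[C@@](C)(O)[C@H](Br)C2 | target

## Step count and risks

Total steps: 8. Longest linear sequence: 8 (from 1; 4-bromophenol enters directly in step 3).

Steps most likely to fail:

**Step 2 (the proposed new step).** The risks are Br+ addition anti to the hydroxyl (which leads to a bromo epoxide), ionization of the tertiary allylic alcohol, and loss of ee if an open cation intervenes. The fallback uses known chemistry, sets out from 1 and returns at 3. The same Me2Zn/Ti(OiPr)4 addition with the mirror-image ligand gives (S)-1,2-dimethylcyclopent-2-en-1-ol F1. VO(acac)2/t-BuOOH epoxidizes syn to the hydroxyl to give (1R,2S,5R)-1,2-dimethyl-6-oxabicyclo[3.1.0]hexan-2-ol F2. BF3·OEt2 (CH2Cl2, −78 °C) effects the established epoxy-alcohol semipinacol with methyl shift to (R)-3-hydroxy-2,2-dimethylcyclopentan-1-one F3. Tf2O/pyridine gives (R)-2,2-dimethyl-3-oxocyclopentyl trifluoromethanesulfonate F4, and Bu4NBr (toluene, rt) displaces it with inversion to give 3. This last displacement is at a neopentyl centre and will be moderate in yield.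

**Step 6.** The sense of induction for the (S,S)-amide is assigned only by analogy with 4-tert-butylcyclohexanone, so if the C6 epimer predominates the (R,R)-amide is used instead. The level of selectivity next to the axial C7 carbonyl is also uncertain, and the C8 enolate could displace the C10 bromide to give a cyclopropane if warmed before triflation. The fallback sets out from 7 and returns at 9. A copper hydride desymmetrizing conjugate reduction (Cu(OAc)2, a chiral bisphosphine such as DTBM-SEGPHOS, (EtO)2MeSiH, t-BuOH, toluene) reduces only the C4=C5 bond and gives (6S,10S)-10-bromo-11,11-dimethylspiro[5.5]undec-1-ene-3,7-dione F5. LiBH(s-Bu)3 (1,4-reduction, which fixes the ring B enolate at C2=C3) followed by LiN(SiMe3)2 (for C7) then gives the bis-enolate 9, which is triflated as in step 6.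

**Step 8.** Facial selectivity is the main risk: the desired product needs Markovnikov opening of the bromonium ion formed anti to the axial C7 carbon, in competition with diaxial pathways that give the 2,3-bis-epimer or the regioisomer. Reaction at C7=C8 is a lesser risk. The fallback sets out from 7 and returns at 12; it sets C2 under steric and thermodynamic control and C3 by reagent control.
- KN(SiMe3)2/PhNTf2 (−78 °C) triflates the only enolizable ketone to give (10S)-10-bromo-11,11-dimethyl-3-oxospiro[5.5]undeca-1,4,7-trien-7-yl trifluoromethanesulfonate F6.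
- MeZnCl/Pd(PPh3)4 gives (10S)-10-bromo-7,11,11-trimethylspiro[5.5]undeca-1,4,7-trien-3-one F7.
- [(Ph3P)CuH]6 (benzene, H2O) reduces both enone C=C bonds to (10S)-10-bromo-7,11,11-trimethylspiro[5.5]undec-7-en-3-one F8.
- The (S,S)-lithium amide with Me3SiCl gives {[(6R,10S)-10-bromo-7,11,11-trimethylspiro[5.5]undeca-2,7-dien-3-yl]oxy}trimethylsilane F9.
- NBS (THF, −78 °C) gives (2R,6R,10S)-2,10-dibromo-7,11,11-trimethylspiro[5.5]undec-7-en-3-one F10, with bromine equatorial and anti to the axial C7 carbon (also the thermodynamic epimer).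
- MeLi in the presence of MeAl(OAr)2 (Ar = 2,6-di-tert-butyl-4-methylphenyl; toluene, −78 °C, cold quench) delivers methyl axially, cis to bromine, to give 12.

## Further compounds

F1 | step 2 | (S)-1,2-dimethylcyclopent-2-en-1-ol | C[C@]1(O)CCC=C1C
F2 | step 2 | (1R,2S,5R)-1,2-dimethyl-6-oxabicyclo[3.1.0]hexan-2-ol | C[C@]1(O)CC[C@H]2O[C@@]12C
F3 | step 2 | (R)-3-hydroxy-2,2-dimethylcyclopentan-1-one | O=C1CC[C@@H](O)C1(C)C
F4 | step 2 | (R)-2,2-dimethyl-3-oxocyclopentyl trifluoromethanesulfonate | O=C1CC[C@@H](OS(=O)(=O)C(F)(F)F)C1(C)C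
F5 | step 6 | (6S,10S)-10-bromo-11,11-dimethylspiro[5.5]undec-1-ene-3,7-dione | O=C1CC[C@H](Br)C(C)(C)[C@@]12CCC(=O)C=C2
F6 | step 8 | (10S)-10-bromo-11,11-dimethyl-3-oxospiro[5.5]undeca-1,4,7-trien-7-yl trifluoromethanesulfonate | O=C1C=CC2(C=C1)C(OS(=O)(=O)C(F)(F)F)=CC[C@H](Br)C2(C)C
F7 | step 8 | (10S)-10-bromo-7,11,11-trimethylspiro[5.5]undeca-1,4,7-trien-3-one | O=C1C=CC2(C=C1)C(C)=CC[C@H](Br)C2(C)C
F8 | step 8 | (10S)-10-bromo-7,11,11-trimethylspiro[5.5]undec-7-en-3-one | O=C1CCC2(CC1)C(C)=CC[C@H](Br)C2(C)C
F9 | step 8 | {[(6R,10S)-10-bromo-7,11,11-trimethylspiro[5.5]undeca-2,7-dien-3-yl]oxy}trimethylsilane | CC1=CC[C@H](Br)C(C)(C)[C@@]12CCC(O[Si](C)(C)C)=CC2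
F10 | step 8 | (2R,6R,10S)-2,10-dibromo-7,11,11-trimethylspiro[5.5]undec-7-en-3-one | CC1=CC[C@H](Br)C(C)(C)[C@@]12CCC(=O)[C@H](Br)C2
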